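**Retrosynthetic overview**

- Feature: C8, the methyl-bearing stereocentre, is bound to the phenolic oxygen of ring B (the 4-allyl-2,6-dimethoxyphenyl ring). C8 with its ether oxygen, its methyl group and C7 is the skeleton of a 2-aryloxypropanoate; C7 carries the acetate and ring A (3,4-dimethoxyphenyl).
- C7–OAc is cut back to the erythro (7R,8S) alcohol. C7–C(ring A) is cut to an (S)-2-aryloxypropanal and a 3,4-dimethoxyphenyl titanium nucleophile (Felkin–Anh addition), and the aldehyde goes back to the ethyl ester.
- C8–O(ring B) is cut to 4-allyl-2,6-dimethoxyphenol and ethyl 2-diazopropanoate: an asymmetric copper-carbene insertion into the phenol O–H bond sets C8.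
- The diazo ester goes back to ethyl 2-methylacetoacetate by deacylative diazo transfer.
- No ring is formed at any point; rings A and B are bought as 4-bromoveratrole and the phenol.

Key step: step 2

Assumption: the (Ra,R,R) antipode of the spiro bis(oxazoline) ligand is taken to deliver the (S)-ester 4; if the sense of induction proves to be the reverse, the (Sa,S,S) antipode is used instead.

**Route**

Step 1
Reactants: 1 ethyl 2-methylacetoacetate
Product: 2 ethyl 2-diazopropanoate
Conditions: 4-acetamidobenzenesulfonyl azide (1.2 equiv), DBU (1.5 equiv), MeCN, 0 °C → rt; pentane extraction, short silica plug, kept cold and handled behind a shield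
Reagents that add atoms: 4-acetamidobenzenesulfonyl azide, CC(=O)Nc1ccc(cc1)S(=O)(=O)N=[N+]=[N-]
Why: Regitz deacylative diazo transfer, in which the DBU enolate of the 2-substituted β-keto ester attacks the terminal nitrogen of the sulfonyl azide and the adduct fragments with transfer of the acetyl group to the sulfonamide nitrogen, leaving the α-diazo ester.

Step 2
Reactants: 3 4-allyl-2,6-dimethoxyphenol; 2 ethyl 2-diazopropanoate
Product: 4 ethyl (S)-2-(4-allyl-2,6-dimethoxyphenoxy)propanoate
Conditions: CuCl (5 mol %), (Ra,R,R)-7,7'-bis(4-phenyl-4,5-dihydrooxazol-2-yl)-1,1'-spirobiindane (6 mol %), NaB[3,5-(CF3)2C6H3]4 (6 mol %), 4 Å MS, CH2Cl2, 25 °C; 2 added over 4 h by syringe pump to 3 (2 equiv); excess 3 recovered by chromatography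
Reagents that add atoms: none
Why: The cationic monovalent copper complex formed from CuCl, the borate and the ligand decomposes 2 with loss of N2 to an electrophilic copper carbene, the phenol oxygen of 3 adds to the carbene carbon to give a copper-bound oxonium ylide, and a 1,2-proton shift releases 4 and the catalyst. The closest known reaction type is the copper-catalysed enantioselective O–H insertion of α-diazopropanoates into phenols with chiral spiro bis(oxazoline) ligands, applied here to a phenol that bears two ortho methoxy groups. No ring is closed; the only new skeletal bond is C8–O(ring B). C8 is the one new stereocentre, and its configuration is decided in the proton shift, which should take place while the ylide is still held on copper inside the ligand pocket, so that the ligand antipode selects the S centre. The step needs O–H insertion to outrun cyclopropanation of the allyl alkene, the 1,2-hydride shift to ethyl acrylate and carbene dimerisation; the first is secured by the much higher nucleophilicity of the phenol oxygen than of an unactivated terminal alkene toward the electrophilic carbene, the others by the choice of copper in place of a dirhodium tetracarboxylate such as Rh2(OAc)4, by slow addition of 2 and by the excess of 3.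

Step 3
Reactants: 4 ethyl (S)-2-(4-allyl-2,6-dimethoxyphenoxy)propanoate
Product: 5 (S)-2-(4-allyl-2,6-dimethoxyphenoxy)propanal
Conditions: iBu2AlH (1.1 equiv, 1 M in toluene), CH2Cl2, −78 °C, 1 h; MeOH at −78 °C, then aq. potassium sodium tartrate; crude aldehyde kept cold, not chromatographed, used at once
Reagents that add atoms: none
Why: Partial reduction of an ester with iBu2AlH, in which the α-aryloxy oxygen should help hold the aluminium hemiacetal as a chelate at −78 °C so that the aldehyde is released only on work-up and C8 is left untouched.

Step 4
Reactants: 5 (S)-2-(4-allyl-2,6-dimethoxyphenoxy)propanal; 6 4-bromoveratrole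
Product: 9 (1R,2S)-2-(4-allyl-2,6-dimethoxyphenoxy)-1-(3,4-dimethoxyphenyl)propan-1-ol, via 3,4-dimethoxyphenyllithium 7 (not isolated), via (3,4-dimethoxyphenyl)titanium triisopropoxide 8 (not isolated)
Conditions: 6 (2.0 equiv), n-BuLi (2.0 equiv), THF, −78 °C, 30 min; ClTi(OiPr)3 (2.1 equiv), −78 → −40 °C; then 5 in THF, −78 → 0 °C; sat. aq. NH4Cl
Reagents that add atoms: none
Why: Bromine–lithium exchange and transmetallation give an aryltitanium triisopropoxide that is weakly Lewis acidic and weakly basic, so it should add to the aldehyde without chelating the hindered aryloxy oxygen and without enolising C8, under polar Felkin–Anh control with the C8–OAr bond anti to the incoming aryl group and the aryl passing the C8 hydrogen, which sets C7 as R and gives the erythro (7R,8S) alcohol.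

Step 5
Reactants: 9 (1R,2S)-2-(4-allyl-2,6-dimethoxyphenoxy)-1-(3,4-dimethoxyphenyl)propan-1-ol
Product: 10 Maceneolignan H, (1R,2S)-2-(4-allyl-2,6-dimethoxyphenoxy)-1-(3,4-dimethoxyphenyl)propyl acetate
Conditions: Ac2O (2 equiv), pyridine (3 equiv), DMAP (5 mol %), CH2Cl2, 0 °C → rt
Reagents that add atoms: acetic anhydride, CC(=O)OC(C)=O
Why: DMAP-catalysed acylation of a secondary alcohol under basic conditions, in which the C7–O bond is not broken and the electron-rich benzylic position is not ionised, so C7 and C8 keep their configuration.

**Compound list**

1 | ethyl 2-methylacetoacetate (ethyl 2-methyl-3-oxobutanoate) | CCOC(=O)C(C)C(C)=O | starting material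
2 | ethyl 2-diazopropanoate | CCOC(=O)C(C)=[N+]=[N-] | intermediate
3 | 4-allyl-2,6-dimethoxyphenol | C=CCc1cc(OC)c(O)c(OC)c1 | starting material
4 | ethyl (S)-2-(4-allyl-2,6-dimethoxyphenoxy)propanoate | C=CCc1cc(OC)c(O[C@@H](C)C(=O)OCC)c(OC)c1 | intermediate
5 | (S)-2-(4-allyl-2,6-dimethoxyphenoxy)propanal | C=CCc1cc(OC)c(O[C@@H](C)C=O)c(OC)c1 | intermediate
6 | 4-bromoveratrole (4-bromo-1,2-dimethoxybenzene) | COc1ccc(Br)cc1OC | starting material
7 | 3,4-dimethoxyphenyllithium | [Li]c1ccc(OC)c(OC)c1 | intermediate
8 | (3,4-dimethoxyphenyl)titanium triisopropoxide | CC(C)O[Ti](OC(C)C)(OC(C)C)c1ccc(OC)c(OC)c1 | intermediate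
9 | (1R,2S)-2-(4-allyl-2,6-dimethoxyphenoxy)-1-(3,4-dimethoxyphenyl)propan-1-ol | C=CCc1cc(OC)c(O[C@@H](C)[C@H](O)c2ccc(OC)c(OC)c2)c(OC)c1 | intermediate
10 | Maceneolignan H, (1R,2S)-2-(4-allyl-2,6-dimethoxyphenoxy)-1-(3,4-dimethoxyphenyl)propyl acetate | C=CCc1cc(OC)c(O[C@@H](C)[C@H](OC(C)=O)c2ccc(OC)c(OC)c2)c(OC)c1 | target

**Step count**

Total steps: 5. Longest linear sequence: 5 steps (1 → 2 → 4 → 5 → 9 → 10); phenol 3 and bromide 6 enter as bought materials.

**Steps most likely to fail, with fallbacks**

Step 2. The two ortho methoxy groups crowd the phenol oxygen and may bind copper, so the insertion could be slow or poorly enantioselective; cyclopropanation of the allyl group or hydride shift of the carbene could then take over. The fallback sets out from phenol 3 and forms the C8–O bond by a Mitsunobu etherification with ethyl (R)-lactate (PPh3, diisopropyl azodicarboxylate, THF, 0 °C → rt). The SN2 displacement of the activated lactate hydroxyl by the phenoxide inverts the carbinol carbon and should give the (S)-ester directly, so the fallback comes back to the route at 4 and step 1 is no longer needed. No compound outside the list arises (F0).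

Step 4. Part of the addition could run through a chelated transition state and give the threo (7S,8S) alcohol, or the basic organometallic could enolise the aldehyde and erode C8. The fallback sets out from ester 4 and avoids the aldehyde. Treatment with MeNH(OMe)·HCl and iPrMgCl (THF, −20 °C) should give the Weinreb amide (S)-2-(4-allyl-2,6-dimethoxyphenoxy)-N-methoxy-N-methylpropanamide F1. Addition of 3,4-dimethoxyphenyllithium 7 (from 6 and n-BuLi as in step 4; THF, −78 °C) should stop at the chelated tetrahedral adduct and give, on work-up, the ketone (S)-2-(4-allyl-2,6-dimethoxyphenoxy)-1-(3,4-dimethoxyphenyl)propan-1-one F2. Reduction with Zn(BH4)2 (Et2O, −20 → 0 °C) is then expected to run under chelation control: zinc bridges the carbonyl and ether oxygens and hydride enters from the face of the C8 hydrogen, which leads to the erythro alcohol. The fallback comes back to the route at 9. The ketone is enolisable at C8, so it would be carried on without delay.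

Step 3. The reduction could run on to the primary alcohol, or the aldehyde could epimerise or hydrate during work-up. The fallback sets out from ester 4 and replaces the partial reduction by a two-step redox sequence. Full reduction with LiAlH4 (THF, 0 °C) should give (S)-2-(4-allyl-2,6-dimethoxyphenoxy)propan-1-ol F3, a stable compound that can be purified and stored. Oxidation with Dess–Martin periodinane (NaHCO3, CH2Cl2, 0 °C → rt) under buffered, non-basic conditions should then give the aldehyde, which is used crude. The fallback comes back to the route at 5.

**Further compounds**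

F0 | step 2 | none | none
F1 | step 4 | (S)-2-(4-allyl-2,6-dimethoxyphenoxy)-N-methoxy-N-methylpropanamide | C=CCc1cc(OC)c(O[C@@H](C)C(=O)N(C)OC)c(OC)c1
F2 | step 4 | (S)-2-(4-allyl-2,6-dimethoxyphenoxy)-1-(3,4-dimethoxyphenyl)propan-1-one | C=CCc1cc(OC)c(O[C@@H](C)C(=O)c2ccc(OC)c(OC)c2)c(OC)c1
F3 | step 3 | (S)-2-(4-allyl-2,6-dimethoxyphenoxy)propan-1-ol | C=CCc1cc(OC)c(O[C@@H](C)CO)c(OC)c1
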